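The constants used here are made up; the flask was simulated.

The vessel, stirred and isothermal, receives first end groups at a steady rate onto second end groups, which can also condense with each other.

first end groups 10 mM (fed, over 1.0 h); second end groups 0.980 equiv; time 30 h

- why nothing more happens at 30 h, or that something still does (all of the first end groups has reacted / it is still moving / the second end groups has run out first)
- links at 30 h, in percent of the first end groups charged

- two of one species on the left: rate k times its square, two consumed each time
- the reaction counts as stopped when no species that holds the first end groups changes by six tenths of a point or more over the second half of the time
- run time (flask): 30 h

1. My reckoning starts from the half-life of fed first end groups at the charged [second end groups], 8.84 min, which is shorter than the 1.0 h feed. I therefore take each as consumed on arrival, so [second end groups] falls in a straight line to zero over 0.980 h.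

2. Self-condensation goes with the square, whose mean along that line is a third of the starting square. Twice 0.44 L mol⁻¹ min⁻¹ times the starting [second end groups] times that duration, over 3, gives 16.9%: the waste number, the share of second end groups lost to self-condensation. Its zero is the flask with no such loss, where links equal the charge of the limiting reagent, the second end groups.

3. Links should reach 81.4% of the first end groups charged.

4. The test: at 10% of the charged [second end groups] the half-life is 88.4 min, longer than the feed, so first end groups accumulate late and the straight line fails there. One number is not enough, and my figure stays an estimate.

The forecast gives 76.8%, below mine, and states: the second end groups has run out first. Of the end, with B the second end groups, it writes “The final decay of B has a time constant of about 1 h, so it is complete well before 30 h”.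

The flask gives 76.8% and the second end groups has run out first, with 0% of them left at 30.0 h. Links move by 5 points at 0.895 equiv or 1.07 equiv of second end groups.

    first end groups + second end groups → links (k1 = 8.0 L mol⁻¹ min⁻¹)
    2 second end groups → self-condensation product (k2 = 0.44 L mol⁻¹ min⁻¹)

The flask's 1.06 mM of self-condensation product holds 21.7% of the second end groups, more than the waste number. In the neighbouring flask, the same but with 0.390 equiv of second end groups, the same reckoning gives a waste number of 2.68% and links of 38.0%. That neighbouring flask ends with 35.7% of links, 8.54% of its second end groups in self-condensation product, and 64% of its first end groups unbound.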